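In percent of the starting material charged, the flask can give at most 90.0 % of product. This figure is the product ceiling: the smaller of the partner charge and the starting material charge less the protic impurity, taken over the starting material charge.

in all of them: partner 0.117 M; free catalyst 0.26 mM
- oak: starting material 0.13 M; protic impurity 2.6 mM; the very flask that is asked about, followed so far
- cedar: starting material 0.065 M; protic impurity 2.6 mM; run made earlier
- flask: starting material 0.13 M; protic impurity 2.60 mM; time 15 h

- oak (time / h: product / %, starting material / %): 0.667: 90.1, 7.9; 1.00: 90.1, 7.4; 1.33: 89.8, 8.4; 2.00: 89.6, 8.1; 3.00: 90.6, 8.2; 5.00: 90.5, 7.3; 8.00: 89.9, 7.7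
- cedar (time / h: product / %, starting material / %): 0.500: 95.2, 0.2; 1.50: 95.3, 0.7; 3.00: 95.5, 0.5; 5.00: 96.4, 0; 6.00: 95.6, 0.2; 8.00: 97.0, 0; 10.0: 97.0, 0.1

(scatter of a reading: 0.5 percentage points)

1. which holds at 15 h: what has brought the reaction to rest, or that it has not come to rest (it is still moving / the partner has run out first / forward and back rates have come level / no working catalyst is left / all of the starting material has reacted)
2. the product standing at 15 h, as a percentage of the starting material charged
3. amount of product if the flask were left three thousand times as long, in percent of the starting material charged

Which side sets the ceiling? One product takes one partner and one starting material, and each protic impurity removes one starting material. The partner charge of 0.117 M stands below the 0.127 M of starting material left after the quench, so partner is the limiting reagent.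

Does the rule hold when the other side is the smaller? In the cedar run starting material sets the ceiling, at 96.0 %, and the cedar product readings run from 95.2 % to 97.0 %.

Has oak reached its ceiling? Oak reads 90.1 % product at 0.667 h and 89.9 % at 8.00 h, with a scatter of 0.5 percentage points. The reckoning leaves 8.00 % of starting material, counting both the free form and what sits on the catalyst as catalyst intermediate A, and oak reads 7.9 % and 7.7 %, which are separate readings from the product ones. A repeat should show both lines flat within that scatter from the first sample.

The reckoning here therefore puts the product at the ceiling at 15 h and after the long wait. The forecast agrees: the partner has run out first, with 90 % at 15 h and 90 % after the long wait. In its words, “Without partner, no further product can form, however long the wait.”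

The flask gives: the partner has run out first, with 90.0 % at 15 h and 90.0 % after the long wait.

    starting material + free catalyst → catalyst intermediate A (k = 2000 M⁻¹ min⁻¹)
    partner + catalyst intermediate A → catalyst intermediate B (k = 2100 M⁻¹ min⁻¹)
    catalyst intermediate B ⇌ free catalyst + product (K = 0.150 M, k = 36.0 min⁻¹)
    starting material + protic impurity → quenched substrate (k = 17.0 M⁻¹ min⁻¹)
    2 free catalyst → spent catalyst (k = 250 M⁻¹ min⁻¹)

The flask stands on its ceiling of 90.0 %, with partner at 0 % of its charge and starting material at 7.82 % of its own. The product figure does not show that catalyst remains: at 15.0 h, 89.9 % of the catalyst charged stands as catalyst intermediate A and 10.1 % as spent catalyst. A neighbour charged with 0.070 M of partner has the ceiling 53.8 %. At 15.0 h it holds 53.8 % of product, with partner at 0 % of its charge and starting material at 44 %.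

Readings and results were computed from invented constants.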